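The route rests on cutting the bond between the guaiacyl ring and C2 of ring 1 (C1, C2, O3, C4, C5), next to the tertiary carbinol C1. The key step exploits the cis relationship of the C1 hydroxyl and the C2 aryl group: a bicyclic enol ether (C1=C2) that already holds ring 2 and the C5 and C6 stereocenters is epoxidised on its convex face, and the epoxy acetal is opened by a diarylzinc that binds to O1 and passes its aryl group to C2 on the same face. One operation forms the aryl–C2 bond, unveils the C1 hydroxyl and sets C1 and C2. The enol ether comes from an anti-aldol-derived lactone.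

Key step: step 10

Numbering used for every compound (that of the target, a 3,7-dioxabicyclo[3.3.0]octane): C1 carbinol bridgehead, C2 aryl-bearing carbon next to it, O3, C4, C5 CH bridgehead, C6 second aryl-bearing carbon, O7, C8; ring 1 = C1–C2–O3–C4–C5, ring 2 = C1–C8–O7–C6–C5. The target is (1S,2R,5R,6R): the C2 aryl group is cis to the C1 hydroxyl (convex face), the C6 aryl group is trans to H5 (concave face).

Assumption: in the MgCl2-catalysed anti-aldol (step 4) the (R)-4-benzyl auxiliary is taken to give the (S)-configured α-carbon by the chelated-enolate model; if the sense were the opposite, the (S)-auxiliary would be used with no other change.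

Step 1
Reactants: 1 4-bromo-2-methoxyphenol
Product: 2 (4-bromo-2-methoxyphenoxy)triisopropylsilane
Conditions: TIPSCl, imidazole, DMF, 23 °C
Reagents that add atoms: chlorotriisopropylsilane (TIPSCl), CC(C)[Si](Cl)(C(C)C)C(C)C
Why: Imidazole-assisted silylation of the phenol; the bulky aryl TIPS ether should survive the organolithium, enolate and hydride steps and leaves with fluoride at the end.

Step 2
Reactants: 3 vanillin
Product: 4 3-methoxy-4-(triisopropylsilyloxy)benzaldehyde
Conditions: TIPSCl, imidazole, DMF, 23 °C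
Reagents that add atoms: chlorotriisopropylsilane (TIPSCl), CC(C)[Si](Cl)(C(C)C)C(C)C
Why: Same silyl ether formation as in step 1; the silyloxy group also makes the later C6 benzylic ether less prone to ionisation than an alkoxy group would.

Step 3
Reactants: 5 (R)-4-benzyl-1,3-oxazolidin-2-one; 6 methyl 4-chloro-4-oxobutanoate
Product: 7 methyl 4-[(4R)-4-benzyl-2-oxo-1,3-oxazolidin-3-yl]-4-oxobutanoate
Conditions: n-BuLi, THF, −78 °C; then 6, −78 → 0 °C
Reagents that add atoms: none
Why: N-Acylation of the lithiated oxazolidinone by the acid chloride, which is far more electrophilic than the methyl ester.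

Step 4
Reactants: 7 methyl 4-[(4R)-4-benzyl-2-oxo-1,3-oxazolidin-3-yl]-4-oxobutanoate; 4 3-methoxy-4-(triisopropylsilyloxy)benzaldehyde
Product: 8 methyl (3S,4R)-3-{[(4R)-4-benzyl-2-oxo-1,3-oxazolidin-3-yl]carbonyl}-4-[3-methoxy-4-(triisopropylsilyloxy)phenyl]-4-(trimethylsilyloxy)butanoate
Conditions: MgCl2 (10 mol %), Et3N, TMSCl, EtOAc, 23 °C
Reagents that add atoms: chlorotrimethylsilane, C[Si](C)(C)Cl
Why: Magnesium-halide-catalysed Evans anti-aldol: the MgCl2-chelated (Z)-enolate of the imide (enolised at C5 only) should add to the non-enolisable aldehyde through a boat transition state on the face away from the benzyl group, setting C5 (S) and C6 (R) anti, while TMSCl traps the aldolate and turns the catalyst over.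

Step 5
Reactants: 8 the anti-aldol silyl ether
Product: 10 (4R)-4-[(R)-hydroxy{3-methoxy-4-(triisopropylsilyloxy)phenyl}methyl]oxolan-2-one, via silyl ether lactone 9 (not isolated)
Conditions: NaBH4, THF/H2O 4:1, 0 → 23 °C; then 10% aq. citric acid, 0 °C
Reagents that add atoms: none
Why: Reductive removal of the auxiliary: NaBH4 should reduce only the exocyclic imide carbonyl (C4), the primary alkoxide lactonises onto the C2 methyl ester while the C6 oxygen is still silylated (so only the ring 1 lactone can form), and the mild acid work-up then removes the TMS group without touching C5 or C6.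

Step 6
Reactants: 10 the hydroxy lactone
Product: 11 (4R)-4-[(R)-{3-methoxy-4-(triisopropylsilyloxy)phenyl}(methylsulfanylmethoxy)methyl]oxolan-2-one
Conditions: Me2S, (PhCO2)2, MeCN, 0 °C
Reagents that add atoms: dimethyl sulfide, CSC
Why: Pummerer-type methylthiomethyl ether formation by the sulfonium species from Me2S and dibenzoyl peroxide, under non-basic conditions that avoid alkoxide-induced translactonisation.

Step 7
Reactants: 11 the methylthiomethyl ether
Product: 13 (1R,5R,6R)-6-[3-methoxy-4-(triisopropylsilyloxy)phenyl]-3,7-dioxabicyclo[3.3.0]octan-2-one, via chloromethyl ether 12 (not isolated)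
Conditions: SO2Cl2, CH2Cl2, −78 °C, then evaporation; LiN(SiMe3)2, THF (dilute), −78 → −20 °C
Reagents that add atoms: none
Why: SO2Cl2 turns the O,S-acetal into the α-chloro ether, and the lithium enolate of the lactone displaces chloride in an intramolecular 5-exo-tet enolate alkylation that forms C1–C8 and closes ring 2; only the cis-fused bicycle is within reach, which sets C1 (R, H1 cis to H5).

Step 8
Reactants: 13 the bicyclic lactone
Product: 14 (1R,5R,6R)-6-[3-methoxy-4-(triisopropylsilyloxy)phenyl]-3,7-dioxabicyclo[3.3.0]octan-2-ol (mixture of anomers)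
Conditions: i-Bu2AlH, CH2Cl2, −78 °C; aq. KNaC4H4O6 work-up
Reagents that add atoms: none
Why: Partial reduction of the lactone by i-Bu2AlH at −78 °C, where the aluminium hemiacetal does not collapse; the anomeric centre C2 is lost in the next step.

Step 9
Reactants: 14 the lactol
Product: 16 (5R,6R)-6-[3-methoxy-4-(triisopropylsilyloxy)phenyl]-3,7-dioxabicyclo[3.3.0]oct-1-ene, via anomeric mesylate 15 (not isolated)
Conditions: MsCl, Et3N, CH2Cl2, −40 → 40 °C; purification on Et3N-deactivated silica
Reagents that add atoms: none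
Why: Dehydration of the 2-deoxy-type lactol through its mesylate (E1 loss to the oxocarbenium ion, then removal of H1 by Et3N), the usual way from lactols to glycal-type enol ethers; C1 becomes sp2 and C5 and C6 are untouched.

Step 10
Reactants: 16 the bicyclic enol ether; 2 (4-bromo-2-methoxyphenoxy)triisopropylsilane
Product: 20 (1S,2R,5R,6R)-2,6-bis[3-methoxy-4-(triisopropylsilyloxy)phenyl]-3,7-dioxabicyclo[3.3.0]octan-1-ol, via epoxy acetal 17 (not isolated), via aryllithium 18 (not isolated), via diarylzinc 19 (not isolated)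
Conditions: 16, DMDO, acetone/CH2Cl2, −78 → 0 °C, evaporate cold; separately 2, n-BuLi, PhMe/n-Bu2O, 0 °C, then ZnBr2 (0.5 equiv); combine in PhMe/n-Bu2O, 0 → 23 °C; aqueous work-up
Reagents that add atoms: dimethyldioxirane (DMDO), CC1(C)OO1
Why: DMDO should epoxidise the electron-rich C1=C2 enol ether on the convex face (the face of H5, away from the endo aryl group on C6), the only face that keeps the ring fusion cis, so C1 receives its oxygen with the S configuration. The Lewis-acidic diarylzinc 19 then binds the epoxide oxygen, the C2–O bond (not C1–O) breaks because only C2 gives an O3-stabilised oxocarbenium ion, and the aryl group is passed from the zinc alkoxide on O1 to C2 within the ion pair, on the face of O1. The closest known reaction type is the syn-selective opening of 1,2-anhydro sugars (glycal epoxides) by diarylzinc or triarylaluminium reagents in non-coordinating solvents, which gives 1,2-cis C-aryl glycosides. No ring is closed; the oxirane, a ring that is not in the target, is made only to carry the oxygen and to steer the aryl group, and it is opened in the same operation. C2 (R) is thus set by the temporary O1–Zn–aryl tether, and attack on the convex face of the cis-fused bicycle points the same way, so the two controls reinforce each other. The step needs syn instead of anti opening and an untouched C6 benzylic ether; toluene/n-Bu2O without copper or coordinating cosolvent should secure the first, the mild Lewis acidity of the zinc species at 0 °C the second.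

Step 11
Reactants: 20 the bis-silyl ether
Product: 21 (1S,2R,5R,6R)-2,6-bis(4-hydroxy-3-methoxyphenyl)-3,7-dioxabicyclo[3.3.0]octan-1-ol (target)
Conditions: Bu4NF, AcOH, THF, 0 °C
Reagents that add atoms: none
Why: Fluoride-induced desilylation of both aryl silyl ethers, with AcOH buffering the phenoxides, so the para-hydroxybenzylic C2 and C6 ethers, which epimerise under acid, never meet acid.

Compound list
1 | 4-bromo-2-methoxyphenol | COc1cc(Br)ccc1O | starting material
2 | (4-bromo-2-methoxyphenoxy)triisopropylsilane | COc1cc(Br)ccc1O[Si](C(C)C)(C(C)C)C(C)C | intermediate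
3 | vanillin (4-hydroxy-3-methoxybenzaldehyde) | COc1cc(C=O)ccc1O | starting material
4 | 3-methoxy-4-(triisopropylsilyloxy)benzaldehyde | COc1cc(C=O)ccc1O[Si](C(C)C)(C(C)C)C(C)C | intermediate
5 | (R)-4-benzyl-1,3-oxazolidin-2-one | O=C1N[C@H](Cc2ccccc2)CO1 | starting material
6 | methyl 4-chloro-4-oxobutanoate | COC(=O)CCC(Cl)=O | starting material
7 | methyl 4-[(4R)-4-benzyl-2-oxo-1,3-oxazolidin-3-yl]-4-oxobutanoate | COC(=O)CCC(=O)N1[C@H](Cc2ccccc2)COC1=O | intermediate
8 | methyl (3S,4R)-3-{[(4R)-4-benzyl-2-oxo-1,3-oxazolidin-3-yl]carbonyl}-4-[3-methoxy-4-(triisopropylsilyloxy)phenyl]-4-(trimethylsilyloxy)butanoate (anti-aldol adduct) | COC(=O)C[C@@H]([C@@H](O[Si](C)(C)C)c1ccc(O[Si](C(C)C)(C(C)C)C(C)C)c(OC)c1)C(=O)N1[C@H](Cc2ccccc2)COC1=O | intermediate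
9 | (4R)-4-[(R)-{3-methoxy-4-(triisopropylsilyloxy)phenyl}(trimethylsilyloxy)methyl]oxolan-2-one | O=C1C[C@H](CO1)[C@@H](O[Si](C)(C)C)c1ccc(O[Si](C(C)C)(C(C)C)C(C)C)c(OC)c1 | intermediate
10 | (4R)-4-[(R)-hydroxy{3-methoxy-4-(triisopropylsilyloxy)phenyl}methyl]oxolan-2-one | O=C1C[C@H](CO1)[C@@H](O)c1ccc(O[Si](C(C)C)(C(C)C)C(C)C)c(OC)c1 | intermediate
11 | (4R)-4-[(R)-{3-methoxy-4-(triisopropylsilyloxy)phenyl}(methylsulfanylmethoxy)methyl]oxolan-2-one | O=C1C[C@H](CO1)[C@@H](OCSC)c1ccc(O[Si](C(C)C)(C(C)C)C(C)C)c(OC)c1 | intermediate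
12 | (4R)-4-[(R)-(chloromethoxy){3-methoxy-4-(triisopropylsilyloxy)phenyl}methyl]oxolan-2-one | O=C1C[C@H](CO1)[C@@H](OCCl)c1ccc(O[Si](C(C)C)(C(C)C)C(C)C)c(OC)c1 | intermediate
13 | (1R,5R,6R)-6-[3-methoxy-4-(triisopropylsilyloxy)phenyl]-3,7-dioxabicyclo[3.3.0]octan-2-one (cis-fused, aryl trans to H5) | O=C1OC[C@@H]2[C@H](c3ccc(O[Si](C(C)C)(C(C)C)C(C)C)c(OC)c3)OC[C@H]12 | intermediate
14 | (1R,5R,6R)-6-[3-methoxy-4-(triisopropylsilyloxy)phenyl]-3,7-dioxabicyclo[3.3.0]octan-2-ol (anomers) | OC1OC[C@@H]2[C@H](c3ccc(O[Si](C(C)C)(C(C)C)C(C)C)c(OC)c3)OC[C@H]12 | intermediate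
15 | (1R,5R,6R)-6-[3-methoxy-4-(triisopropylsilyloxy)phenyl]-3,7-dioxabicyclo[3.3.0]octan-2-yl methanesulfonate | CS(=O)(=O)OC1OC[C@@H]2[C@H](c3ccc(O[Si](C(C)C)(C(C)C)C(C)C)c(OC)c3)OC[C@H]12 | intermediate
16 | (5R,6R)-6-[3-methoxy-4-(triisopropylsilyloxy)phenyl]-3,7-dioxabicyclo[3.3.0]oct-1-ene | C1OC=C2CO[C@@H](c3ccc(O[Si](C(C)C)(C(C)C)C(C)C)c(OC)c3)[C@@H]12 | intermediate
17 | (1S,2R,5R,6R)-1,2-epoxy-6-[3-methoxy-4-(triisopropylsilyloxy)phenyl]-3,7-dioxabicyclo[3.3.0]octane (epoxide oxygen cis to H5) | C1O[C@@H]2O[C@@]23CO[C@@H](c4ccc(O[Si](C(C)C)(C(C)C)C(C)C)c(OC)c4)[C@@H]13 | intermediate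
18 | [3-methoxy-4-(triisopropylsilyloxy)phenyl]lithium | [Li]c1ccc(O[Si](C(C)C)(C(C)C)C(C)C)c(OC)c1 | intermediate
19 | bis[3-methoxy-4-(triisopropylsilyloxy)phenyl]zinc | COc1cc([Zn]c2ccc(O[Si](C(C)C)(C(C)C)C(C)C)c(OC)c2)ccc1O[Si](C(C)C)(C(C)C)C(C)C | intermediate
20 | (1S,2R,5R,6R)-2,6-bis[3-methoxy-4-(triisopropylsilyloxy)phenyl]-3,7-dioxabicyclo[3.3.0]octan-1-ol | COc1cc([C@H]2OC[C@@H]3[C@H](c4ccc(O[Si](C(C)C)(C(C)C)C(C)C)c(OC)c4)OC[C@]23O)ccc1O[Si](C(C)C)(C(C)C)C(C)C | intermediate
21 | (1S,2R,5R,6R)-2,6-bis(4-hydroxy-3-methoxyphenyl)-3,7-dioxabicyclo[3.3.0]octan-1-ol | COc1cc([C@H]2OC[C@@H]3[C@H](c4ccc(O)c(OC)c4)OC[C@]23O)ccc1O | target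

Total step count: 11. Longest linear sequence: 9 steps (steps 3, 4, 5, 6, 7, 8, 9, 10, 11 from 5; the same length from vanillin through step 2).

Steps most likely to fail

Step 10 (key step). The epoxy acetal may open with inversion by attack from outside instead of by delivery from zinc. The zinc alkoxide next to the oxocarbenium centre may also undergo a 1,2-shift (semipinacol-type ring contraction). The Lewis acid may epimerise C6 by reversible ionisation of the benzylic C6–O7 bond. The fallback sets out from 13 and comes back at 20, with the oxygen and the aryl group brought in separately. The potassium enolate of 13 (KN(SiMe3)2, THF, −78 °C) would be hydroxylated with 2-(phenylsulfonyl)-3-phenyloxaziridine to (1S,5R,6R)-1-hydroxy-6-[3-methoxy-4-(triisopropylsilyloxy)phenyl]-3,7-dioxabicyclo[3.3.0]octan-2-one F1; the ring fusion forces the new C1–O bond cis to H5. i-Bu2AlH (CH2Cl2, −78 °C) would reduce F1 to the lactol diol F2. The aryl Grignard reagent [3-methoxy-4-(triisopropylsilyloxy)phenyl]magnesium bromide F3 (from 2 and Mg in THF, used in excess) would add to the open α-hydroxy aldehyde form of F2 under chelation control by the C1 magnesium alkoxide, from the side of C8, to give the triol F4. A Mitsunobu cycloetherification (PPh3, diisopropyl azodicarboxylate, THF, 0 °C) activates only the primary C4 hydroxyl and should close ring 1 with retention at C2, giving 20.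

Step 7. SO2Cl2 or the sulfenyl chloride formed from it may attack the electron-rich arene. The benzylic chloromethyl ether may ionise at C6. The enolate may alkylate between molecules instead of closing ring 2. The fallback sets out from 10 and comes back at 13. It brings in C8 at the aldehyde oxidation level. Claisen formylation of 10 (NaH, HCO2Et, THF, then AcOH) would give the α-formyl lactone, which should rest as the bicyclic hemiacetal (5R,6R)-8-hydroxy-6-[3-methoxy-4-(triisopropylsilyloxy)phenyl]-3,7-dioxabicyclo[3.3.0]octan-2-one F5. MsCl/Et3N (CH2Cl2, 0 °C) would dehydrate it to the vinylogous carbonate (5R,6R)-6-[3-methoxy-4-(triisopropylsilyloxy)phenyl]-3,7-dioxabicyclo[3.3.0]oct-1(8)-en-2-one F6. Hydrogenation of C1=C8 (H2, Rh/Al2O3, EtOAc) can only give the cis-fused lactone 13.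

Step 9. The anomeric mesylate (or the chloride formed from it) may fail to eliminate, or the acid-labile enol ether may hydrate or oligomerise during reaction and isolation. The fallback sets out from 13 and comes back at 16, without passing through the lactol. KN(SiMe3)2 and PhNTf2 (THF, −78 °C) would convert 13 into the ketene acetal triflate (5R,6R)-6-[3-methoxy-4-(triisopropylsilyloxy)phenyl]-3,7-dioxabicyclo[3.3.0]oct-1-en-2-yl trifluoromethanesulfonate F7. Reduction with Bu3SnH, Pd(PPh3)4 and LiCl in THF would replace the triflate by hydrogen and give 16 under neutral conditions.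

Further compounds
F1 | step 10 | (1S,5R,6R)-1-hydroxy-6-[3-methoxy-4-(triisopropylsilyloxy)phenyl]-3,7-dioxabicyclo[3.3.0]octan-2-one | O=C1OC[C@@H]2[C@H](c3ccc(O[Si](C(C)C)(C(C)C)C(C)C)c(OC)c3)OC[C@]12O
F2 | step 10 | (1S,5R,6R)-6-[3-methoxy-4-(triisopropylsilyloxy)phenyl]-3,7-dioxabicyclo[3.3.0]octane-1,2-diol (anomers) | OC1OC[C@@H]2[C@H](c3ccc(O[Si](C(C)C)(C(C)C)C(C)C)c(OC)c3)OC[C@]12O
F3 | step 10 | [3-methoxy-4-(triisopropylsilyloxy)phenyl]magnesium bromide | Br[Mg]c1ccc(O[Si](C(C)C)(C(C)C)C(C)C)c(OC)c1
F4 | step 10 | (3S,4R,5R)-3-[(R)-hydroxy{3-methoxy-4-(triisopropylsilyloxy)phenyl}methyl]-4-(hydroxymethyl)-5-[3-methoxy-4-(triisopropylsilyloxy)phenyl]oxolan-3-ol | OC[C@@H]1[C@H](c2ccc(O[Si](C(C)C)(C(C)C)C(C)C)c(OC)c2)OC[C@]1(O)[C@H](O)c1ccc(O[Si](C(C)C)(C(C)C)C(C)C)c(OC)c1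
F5 | step 7 | (5R,6R)-8-hydroxy-6-[3-methoxy-4-(triisopropylsilyloxy)phenyl]-3,7-dioxabicyclo[3.3.0]octan-2-one (hemiacetal form of the α-formyl lactone) | O=C1OC[C@@H]2[C@H](c3ccc(O[Si](C(C)C)(C(C)C)C(C)C)c(OC)c3)OC(O)C12
F6 | step 7 | (5R,6R)-6-[3-methoxy-4-(triisopropylsilyloxy)phenyl]-3,7-dioxabicyclo[3.3.0]oct-1(8)-en-2-one | O=C1OC[C@@H]2[C@H](c3ccc(O[Si](C(C)C)(C(C)C)C(C)C)c(OC)c3)OC=C12
F7 | step 9 | (5R,6R)-6-[3-methoxy-4-(triisopropylsilyloxy)phenyl]-3,7-dioxabicyclo[3.3.0]oct-1-en-2-yl trifluoromethanesulfonate | C1OC(OS(=O)(=O)C(F)(F)F)=C2CO[C@@H](c3ccc(O[Si](C(C)C)(C(C)C)C(C)C)c(OC)c3)[C@@H]12
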